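The route rests on opening the γ-lactone ring (O1–C2–C3–C4–C5) across C2–C3 and O1–C5. This exposes a 2-alkyl-3-oxosuccinate, whose ketone carbon becomes the quaternary C2, and acrolein, which supplies C3–C5. In one carbene-catalysed operation the acrolein homoenolate adds to the ketone and the alkoxide lactonises, creating the ring, two skeletal bonds and both stereocenters. The step exploits the acidity of C1′–H, held between the C2 ketone and its own ester, so that the racemic keto diester is funnelled into one stereoisomer. The precursor is a dibenzyl keto diester carrying a ten-carbon chain that ends in a silyl ether; the D-malate is attached afterwards and hydrogenolysis finishes the synthesis.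

Key step: step 4

Remark: the lactone part of the target is (1′S,2R) and the malate is (R), bound through C1, the carboxyl next to its carbinol carbon; locants are O1, C2 (quaternary), C3, C4, C5 (carbonyl) and C1′ for the side-chain methine.

Remark: the sense of induction of the triazolium salt in step 4 is assumed as written; its mirror-image salt is equally available and would be used if a pilot run gave the (2S) series.

Step 1
Reactants: 1 12-hydroxydodecanoic acid
Product: 2 benzyl 12-hydroxydodecanoate
Conditions: BnBr (1.1 equiv), KHCO3 (1.5 equiv), DMF, rt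
Reagents that add atoms: benzyl bromide, BrCc1ccccc1
Why: Carboxylate O-alkylation (SN2) under bicarbonate, which deprotonates only the acid, so the primary alcohol stays free.

Step 2
Reactants: 2 benzyl 12-hydroxydodecanoate
Product: 3 benzyl 12-[(tert-butyldimethylsilyl)oxy]dodecanoate
Conditions: TBSCl (1.2 equiv), imidazole (2 equiv), CH2Cl2, 0 °C to rt
Reagents that add atoms: tert-butyldimethylsilyl chloride, CC(C)(C)[Si](C)(C)Cl
Why: Imidazole-mediated silylation of the primary alcohol gives a silyl ether that should tolerate the amide base of step 3 and the carbene of step 4.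

Step 3
Reactants: 3 benzyl 12-[(tert-butyldimethylsilyl)oxy]dodecanoate; 4 dibenzyl oxalate
Product: 6 dibenzyl 2-[10-(tert-butyldimethylsilyloxy)decyl]-3-oxobutanedioate (racemic keto–enol mixture), via lithium ester enolate 5 (not isolated)
Conditions: LDA (1.05 equiv), THF, −78 °C; cannula into 4 (1.5 equiv), THF, −78 to −40 °C; AcOH quench
Reagents that add atoms: none
Why: Crossed Claisen condensation in which the preformed ester enolate acylates the non-enolisable oxalate, the product being held as its stabilised enolate until the quench, which should block a second addition; C1′ stays labile, so no stereocenter is fixed here.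

Step 4
Reactants: 6 dibenzyl 2-[10-(tert-butyldimethylsilyloxy)decyl]-3-oxobutanedioate; 7 acrolein
Product: 8 benzyl (2R)-2-[(1S)-1-(benzyloxycarbonyl)-11-(tert-butyldimethylsilyloxy)undecyl]-5-oxooxolane-2-carboxylate
Conditions: (5aS,10bR)-2-mesityl-5a,10b-dihydro-4H,6H-indeno[2,1-b][1,2,4]triazolo[4,3-d][1,4]oxazin-2-ium chloride (15 mol%), i-Pr2NEt (20 mol%), 4 Å MS, toluene, 0 °C to rt; 7 (3 equiv, freshly distilled) by syringe pump over 10 h
Reagents that add atoms: none
Why: Proposed new method: the triazolylidene adds to the aldehyde of 7, proton transfer gives the conjugated Breslow intermediate (a homoenolate), its β-carbon attacks the ketone carbon of 6 to form C2–C3, and the tertiary alkoxide then acylates the acyl azolium to form O1–C5 and release the carbene. The closest known reaction type is the carbene-catalysed (3+2) homoenolate annulation of β-substituted enals with α-keto esters, including dynamic kinetic versions on β-halo α-keto esters, whereas unsubstituted acrolein and a keto ester with a β-alkoxycarbonyl group lie outside that scope. The lactone ring closes by 5-exo-trig addition–elimination at the acyl azolium carbonyl. C2 is set by the catalyst, whose aminoindane backbone and N-mesityl group leave one face of the ketone open to the bound homoenolate, and C1′ is set by substrate control in an open staggered (Felkin–Anh-type) transition state with the C1′ ester anti to the forming bond, the alkyl chain next to the ketone oxygen and H toward the C2 ester, so that the (1′S) epimer should be the matched partner for (2R) attack while the (1′R) epimer is returned through the enol by the catalytic amine. The step needs chemoselectivity for the ketone of 6 over the aldehyde of a second acrolein and over conjugate addition or proton transfer from the C–H acidic substrate, and the high electrophilicity of the 1,2-dicarbonyl, the sub-stoichiometric hindered base and the slow feed of acrolein are meant to secure it.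

Step 5
Reactants: 8 benzyl (2R)-2-[(1S)-1-(benzyloxycarbonyl)-11-(tert-butyldimethylsilyloxy)undecyl]-5-oxooxolane-2-carboxylate
Product: 9 benzyl (2R)-2-[(1S)-1-(benzyloxycarbonyl)-11-hydroxyundecyl]-5-oxooxolane-2-carboxylate
Conditions: HF·pyridine, pyridine, THF, 0 °C to rt
Reagents that add atoms: none
Why: Acidic fluoride desilylation cleaves the Si–O bond without base, so the lactone, the benzyl esters and the C1′–H next to the ester (open to epimerisation or E1cB ring opening under basic fluoride) should stay untouched.

Step 6
Reactants: 10 (R)-malic acid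
Product: 11 (3R)-2,5-dioxooxolan-3-yl trifluoroacetate (O-trifluoroacetyl-D-malic anhydride)
Conditions: TFAA (neat, excess), 0 °C to rt; volatiles removed in vacuo, used crude
Reagents that add atoms: trifluoroacetic anhydride, O=C(OC(=O)C(F)(F)F)C(F)(F)F
Why: O-Acylation and dehydrative cyclisation of the 1,4-diacid to the five-membered anhydride with trifluoroacetic anhydride, a known activation of malic acid that does not touch the C–O bond of the stereocenter, which stays (R).

Step 7
Reactants: 9 benzyl (2R)-2-[(1S)-1-(benzyloxycarbonyl)-11-hydroxyundecyl]-5-oxooxolane-2-carboxylate; 11 (3R)-2,5-dioxooxolan-3-yl trifluoroacetate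
Product: 13 (3R)-4-({(11S)-11-(benzyloxycarbonyl)-11-[(2R)-2-(benzyloxycarbonyl)-5-oxooxolan-2-yl]undecyl}oxy)-3-hydroxy-4-oxobutanoic acid, via O-trifluoroacetyl half-ester 12 (not isolated)
Conditions: 11 (3 equiv), THF, rt, no base; then MeOH, rt
Reagents that add atoms: none
Why: Regioselective alcoholysis of the O-acylmalic anhydride, in which the primary alcohol opens the carbonyl next to the electron-withdrawing trifluoroacetoxy group (C1), followed by methanolysis of the labile trifluoroacetate; no base is present, so neither elimination to maleic anhydride nor racemisation is expected.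

Step 8
Reactants: 13 (3R)-4-({(11S)-11-(benzyloxycarbonyl)-11-[(2R)-2-(benzyloxycarbonyl)-5-oxooxolan-2-yl]undecyl}oxy)-3-hydroxy-4-oxobutanoic acid
Product: 14 (2R)-2-[(1S)-1-carboxy-11-{[(2R)-3-carboxy-2-hydroxypropanoyl]oxy}undecyl]-5-oxooxolane-2-carboxylic acid
Conditions: H2 (1 atm), 10% Pd/C, EtOAc, rt
Reagents that add atoms: none
Why: Catalytic hydrogenolysis of the two benzyl esters under neutral conditions, to which the lactone, the aliphatic malate ester and the three stereocenters are inert.

Compound list
1 | 12-hydroxydodecanoic acid | OCCCCCCCCCCCC(=O)O | starting material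
2 | benzyl 12-hydroxydodecanoate | OCCCCCCCCCCCC(=O)OCc1ccccc1 | intermediate
3 | benzyl 12-[(tert-butyldimethylsilyl)oxy]dodecanoate | CC(C)(C)[Si](C)(C)OCCCCCCCCCCCC(=O)OCc1ccccc1 | intermediate
4 | dibenzyl oxalate | O=C(OCc1ccccc1)C(=O)OCc1ccccc1 | starting material
5 | lithium enolate of benzyl 12-[(tert-butyldimethylsilyl)oxy]dodecanoate | [Li+].[O-]C(OCc1ccccc1)=CCCCCCCCCCCO[Si](C)(C)C(C)(C)C | intermediate
6 | dibenzyl 2-[10-(tert-butyldimethylsilyloxy)decyl]-3-oxobutanedioate (racemic) | O=C(OCc1ccccc1)C(=O)C(CCCCCCCCCCO[Si](C)(C)C(C)(C)C)C(=O)OCc1ccccc1 | intermediate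
7 | acrolein | C=CC=O | starting material
8 | benzyl (2R)-2-[(1S)-1-(benzyloxycarbonyl)-11-(tert-butyldimethylsilyloxy)undecyl]-5-oxooxolane-2-carboxylate | CC(C)(C)[Si](C)(C)OCCCCCCCCCC[C@H](C(=O)OCc1ccccc1)[C@@]2(C(=O)OCc1ccccc1)CCC(=O)O2 | intermediate
9 | benzyl (2R)-2-[(1S)-1-(benzyloxycarbonyl)-11-hydroxyundecyl]-5-oxooxolane-2-carboxylate | OCCCCCCCCCC[C@H](C(=O)OCc1ccccc1)[C@@]2(C(=O)OCc1ccccc1)CCC(=O)O2 | intermediate
10 | (R)-malic acid (D-malic acid) | OC(=O)C[C@@H](O)C(=O)O | starting material
11 | (3R)-2,5-dioxooxolan-3-yl trifluoroacetate | O=C1C[C@@H](OC(=O)C(F)(F)F)C(=O)O1 | intermediate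
12 | (3R)-4-({(11S)-11-(benzyloxycarbonyl)-11-[(2R)-2-(benzyloxycarbonyl)-5-oxooxolan-2-yl]undecyl}oxy)-4-oxo-3-(trifluoroacetoxy)butanoic acid | OC(=O)C[C@@H](OC(=O)C(F)(F)F)C(=O)OCCCCCCCCCC[C@H](C(=O)OCc1ccccc1)[C@@]2(C(=O)OCc1ccccc1)CCC(=O)O2 | intermediate
13 | (3R)-4-({(11S)-11-(benzyloxycarbonyl)-11-[(2R)-2-(benzyloxycarbonyl)-5-oxooxolan-2-yl]undecyl}oxy)-3-hydroxy-4-oxobutanoic acid | OC(=O)C[C@@H](O)C(=O)OCCCCCCCCCC[C@H](C(=O)OCc1ccccc1)[C@@]2(C(=O)OCc1ccccc1)CCC(=O)O2 | intermediate
14 | (2R)-2-[(1S)-1-carboxy-11-{[(2R)-3-carboxy-2-hydroxypropanoyl]oxy}undecyl]-5-oxooxolane-2-carboxylic acid | O=C(O)C[C@@H](O)C(=O)OCCCCCCCCCC[C@H](C(=O)O)[C@@]1(C(=O)O)CCC(=O)O1 | target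

Total step count: 8. Longest linear sequence: 7 steps (steps 1–5, 7 and 8, from 12-hydroxydodecanoic acid); step 6 is a one-step side branch.

Steps most likely to fail

1. Step 4.
- What may go wrong: acrolein may be consumed by self-annulation or oligomerisation before it meets the ketone. The acidic substrate may protonate the homoenolate at its β-carbon, after which the acyl azolium would acylate the enol oxygen. The catalytic base may trigger conjugate addition of the enolate of 6 to acrolein. The catalyst's facial preference and the substrate bias at C1′ may not reinforce each other, eroding diastereo- and enantioselectivity.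
- Fallback (known chemistry, different bond construction, C1′–C2 instead of C2–C3): it sets out from 3 and comes back at 8. Enolate 5, generated from 3 as in step 3, is added at −78 °C to dibenzyl 2-oxopentanedioate F1, itself prepared from 2-oxoglutaric acid, benzyl bromide and caesium carbonate in DMF. Aldol addition to the keto group and, on warming, 5-exo-trig lactonisation of the tertiary alkoxide onto the distal benzyl ester should give racemic benzyl 2-[1-(benzyloxycarbonyl)-11-(tert-butyldimethylsilyloxy)undecyl]-5-oxooxolane-2-carboxylate F2 as a mixture of both C1′ epimers. The unlike (1′S*,2R*) diastereomer is separated on silica and resolved by preparative chromatography on a chiral stationary phase to give 8. This gives up asymmetric induction in exchange for reliability.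

2. Step 7.
- What may go wrong: the alcohol may attack the distal anhydride carbonyl (C4), giving the regioisomeric malate ester. Acylation by a dilute, precious alcohol may be slow. The trifluoroacetyl group may be transferred to the alcohol instead, which stalls conversion until the methanol treatment returns 9.
- Fallback (regiochemistry fixed by protection, alcohol carbon used as the electrophile): it sets out from 9 and 10 and comes back at 14. Acid 10 is converted with 2,2-dimethoxypropane and catalytic TsOH into [(4R)-2,2-dimethyl-5-oxo-1,3-dioxolan-4-yl]acetic acid F3, which ties up the C1 carboxyl and the hydroxyl. The free C4 acid is benzylated (BnBr, Et3N, acetone) to benzyl 2-[(4R)-2,2-dimethyl-5-oxo-1,3-dioxolan-4-yl]acetate F4. Aqueous acetic acid then hydrolyses the acetonide to (2R)-4-(benzyloxy)-2-hydroxy-4-oxobutanoic acid F5. In parallel, 9 is converted with I2, PPh3 and imidazole in CH2Cl2 into benzyl (2R)-2-[(1S)-1-(benzyloxycarbonyl)-11-iodoundecyl]-5-oxooxolane-2-carboxylate F6. Alkylation of F5 by F6 with Cs2CO3 in DMF (SN2 at the primary iodide by the carboxylate, the free α-hydroxyl being inert) should give benzyl (3R)-4-({(11S)-11-(benzyloxycarbonyl)-11-[(2R)-2-(benzyloxycarbonyl)-5-oxooxolan-2-yl]undecyl}oxy)-3-hydroxy-4-oxobutanoate F7. Hydrogenolysis of its three benzyl esters (H2, Pd/C, EtOAc) gives 14.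

3. Step 3.
- What may go wrong: proton transfer from the acidic product to unreacted ester enolate may stall conversion. Self-condensation of the ester may compete. The enol-rich keto diester may be partly lost on silica.
- Fallback (aldol addition followed by oxidation instead of acylation): it sets out from 3 and comes back at 6. Enolate 5, generated from 3 with LDA at −78 °C, is added to benzyl glyoxylate F8, freshly prepared by periodic acid cleavage of dibenzyl L-tartrate in ether. This should give dibenzyl 2-[10-(tert-butyldimethylsilyloxy)decyl]-3-hydroxybutanedioate F9 as a diastereomer mixture of no consequence. Dess–Martin oxidation (CH2Cl2, NaHCO3, rt) of the secondary alcohol then gives 6.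

Further compounds
F1 | step 4 | dibenzyl 2-oxopentanedioate | O=C(OCc1ccccc1)C(=O)CCC(=O)OCc1ccccc1
F2 | step 4 | racemic benzyl 2-[1-(benzyloxycarbonyl)-11-(tert-butyldimethylsilyloxy)undecyl]-5-oxooxolane-2-carboxylate (both C1′ epimers) | CC(C)(C)[Si](C)(C)OCCCCCCCCCCC(C(=O)OCc1ccccc1)C2(C(=O)OCc1ccccc1)CCC(=O)O2
F3 | step 7 | [(4R)-2,2-dimethyl-5-oxo-1,3-dioxolan-4-yl]acetic acid | OC(=O)C[C@H]1OC(C)(C)OC1=O
F4 | step 7 | benzyl 2-[(4R)-2,2-dimethyl-5-oxo-1,3-dioxolan-4-yl]acetate | O=C(C[C@H]1OC(C)(C)OC1=O)OCc1ccccc1
F5 | step 7 | (2R)-4-(benzyloxy)-2-hydroxy-4-oxobutanoic acid | O=C(C[C@@H](O)C(=O)O)OCc1ccccc1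
F6 | step 7 | benzyl (2R)-2-[(1S)-1-(benzyloxycarbonyl)-11-iodoundecyl]-5-oxooxolane-2-carboxylate | ICCCCCCCCCC[C@H](C(=O)OCc1ccccc1)[C@@]2(C(=O)OCc1ccccc1)CCC(=O)O2
F7 | step 7 | benzyl (3R)-4-({(11S)-11-(benzyloxycarbonyl)-11-[(2R)-2-(benzyloxycarbonyl)-5-oxooxolan-2-yl]undecyl}oxy)-3-hydroxy-4-oxobutanoate | O=C(C[C@@H](O)C(=O)OCCCCCCCCCC[C@H](C(=O)OCc1ccccc1)[C@@]2(C(=O)OCc1ccccc1)CCC(=O)O2)OCc1ccccc1
F8 | step 3 | benzyl glyoxylate | O=CC(=O)OCc1ccccc1
F9 | step 3 | dibenzyl 2-[10-(tert-butyldimethylsilyloxy)decyl]-3-hydroxybutanedioate (diastereomer mixture) | OC(C(=O)OCc1ccccc1)C(CCCCCCCCCCO[Si](C)(C)C(C)(C)C)C(=O)OCc1ccccc1
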